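**Retrosynthetic overview**
- The ester is made last: target ⇒ anti-1,3-diol + 4-acetoxybenzoyl chloride; the diol ⇒ trans-fused β-ketol by hydroxyl-directed reduction.
- Five-membered ring (closed second): aldol closure of a regiodefined samarium enolate of the cycloheptenedione onto a pendant isopropyl ketone, which is unmasked from the prenyl end by epoxidation and a 1,2-hydride shift.
- Seven-membered ring (closed first): cationic 1,7-closure of an acyclic (2Z,6E)-farnesoyl chloride; a silyl group at C5 steers the acyl cation to the fully substituted C7 and relays chirality to the quaternary centre.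
- Acyclic C15 chain: geranial (C10) + methyl 3-methylbut-3-enoate (C5) by asymmetric vinylogous aldol–lactonisation, then silylative opening of the allylic lactone.
- Ring order: seven-membered first, five-membered second, across the same two C–C bonds as the presumed farnesyl → daucane cyclisation.

Assumption: in step 1 the (S)-bisphosphine gives the (6S)-lactone; if the sense of induction is the opposite, the (R)-ligand is used.

**Step 1**
Reactants: 1 geranial [(2E)-3,7-dimethylocta-2,6-dienal]; 2 methyl 3-methylbut-3-enoate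
Product: 3 (6S)-6-[(1E)-2,6-dimethylhepta-1,5-dien-1-yl]-4-methyl-5,6-dihydro-2H-pyran-2-one
Conditions: [Cu(MeCN)4]PF6 (5 mol %), (S)-DTBM-SEGPHOS (6 mol %), Et3N (10 mol %), THF, −20 °C to rt
Reagents that add atoms: none
Why: Copper-catalysed direct asymmetric vinylogous aldol reaction (γ-attack of the copper dienolate on the aldehyde) followed by lactonisation of the (Z)-δ-hydroxy enoate, the chiral bisphosphine setting C6 (S) while the (E)-alkene of geranial is carried over unchanged.

**Step 2**
Reactants: 3 (6S)-6-[(1E)-2,6-dimethylhepta-1,5-dien-1-yl]-4-methyl-5,6-dihydro-2H-pyran-2-one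
Product: 5 (2Z,5R,6E)-3,7,11-trimethyl-5-(trimethylsilyl)dodeca-2,6,10-trienoic acid, via silyl ester 4 (not isolated)
Conditions: Pd(dba)2 (5 mol %), LiCl (20 mol %), Me3SiSiMe3 (1.5 equiv), DMF, 80 °C; then aqueous citric acid
Reagents that add atoms: hexamethyldisilane, C[Si](C)(C)[Si](C)(C)C
Why: Palladium-catalysed allylic silylation with a disilane (Tsuji type), in which zerovalent palladium ionises the allylic lactone C–O bond with inversion and delivers silicon from the metal to the less hindered allyl terminus with retention, so C5 is set (R) by net inversion, the (2Z)-acid is released and the (6E)-alkene is kept.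

**Step 3**
Reactants: 5 (2Z,5R,6E)-3,7,11-trimethyl-5-(trimethylsilyl)dodeca-2,6,10-trienoic acid
Product: 7 (7S)-3,7-dimethyl-7-(4-methylpent-3-en-1-yl)cyclohepta-2,5-dien-1-one, via acid chloride 6 (not isolated)
Conditions: 1-chloro-N,N,2-trimethylprop-1-en-1-amine (1.1 equiv), CH2Cl2, 0 °C; then SnCl4 (1.1 equiv), −78 °C, 0.01 M
Reagents that add atoms: none
Why: Intramolecular Friedel–Crafts-type acylation of an allylsilane (anti SE2′), in which the (Z)-acyl cation attacks C7 anti to the C–Si bond while silicon stabilises the charge at C6 and then leaves, so the seven-membered ring and the quaternary centre C7 (S) form with 1,3-chirality transfer from C5.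

**Step 4**
Reactants: 7 (7S)-3,7-dimethyl-7-(4-methylpent-3-en-1-yl)cyclohepta-2,5-dien-1-one
Product: 9 (7S)-3,7-dimethyl-7-(4-methyl-3-oxopentyl)cyclohepta-2,5-dien-1-one, via epoxide 8 (not isolated)
Conditions: mCPBA (1.05 equiv), CH2Cl2, 0 °C; NaHCO3 wash, dry; then BF3·OEt2 (0.3 equiv), CH2Cl2, −78 °C
Reagents that add atoms: 3-chloroperoxybenzoic acid (mCPBA), OOC(=O)c1cccc(Cl)c1
Why: Chemoselective Prilezhaev epoxidation of the most electron-rich (trisubstituted, remote) alkene followed by Meinwald rearrangement, where the tertiary cation takes a hydride from the adjacent carbon to give the isopropyl ketone; no stereocentre is created and C7 is untouched.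

**Step 5**
Reactants: 9 (7S)-3,7-dimethyl-7-(4-methyl-3-oxopentyl)cyclohepta-2,5-dien-1-one
Product: 11 (7R)-6-bromo-3,7-dimethyl-7-(4-methyl-3-oxopentyl)cyclohept-2-ene-1,5-dione (both C6 epimers), via bromohydrin 10 (not isolated)
Conditions: NBS (1.1 equiv), DMSO/H2O 10:1, 0 °C; then IBX (1.5 equiv), rt
Reagents that add atoms: N-bromosuccinimide, O=C1CCC(=O)N1Br; water, O
Why: Bromohydrin formation on the only isolated alkene, with water opening the bromonium ion at the less hindered C5 (C6 is neopentyl), then IBX oxidation to the α-bromo ketone; the bromide configuration is irrelevant because it is lost in step 6, and the C7 descriptor changes to R only because bromine raises the CIP rank of C6.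

**Step 6**
Reactants: 11 (7R)-6-bromo-3,7-dimethyl-7-(4-methyl-3-oxopentyl)cyclohept-2-ene-1,5-dione
Product: 12 (3R,3aR,8aS)-3-hydroxy-6,8a-dimethyl-3-(propan-2-yl)-1,2,3,3a,5,8a-hexahydroazulene-4,8-dione
Conditions: SmI2 (2.2 equiv, 0.1 M in THF), THF, −78 °C, then 0 °C for 1 h, substrate 5 mM; pH 7 phosphate buffer
Reagents that add atoms: none
Why: Samarium diiodide Reformatsky-type aldol cyclisation, in which the regiodefined trivalent samarium enolate closes the five-membered ring onto the isopropyl ketone through an O–Sm–O chelated transition state that places the new hydroxyl syn to the C4 carbonyl (C3 R), and reversible aldolisation of the aldolate at 0 °C is relied on to settle the ring fusion as trans (C3a R).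

**Step 7**
Reactants: 12 (3R,3aR,8aS)-3-hydroxy-6,8a-dimethyl-3-(propan-2-yl)-1,2,3,3a,5,8a-hexahydroazulene-4,8-dione
Product: 13 (3R,3aS,4S,8aS)-3,4-dihydroxy-6,8a-dimethyl-3-(propan-2-yl)-2,3,3a,4,5,8a-hexahydroazulen-8(1H)-one
Conditions: Me4N[BH(OAc)3] (5 equiv), MeCN/AcOH 1:1, −25 °C
Reagents that add atoms: none
Why: Evans–Saksena hydroxyl-directed reduction, in which the alkoxyborohydride formed at the tertiary hydroxyl delivers hydride intramolecularly to the β-carbonyl from the hydroxyl face to give the 1,3-anti diol (C4 S), leaving the undirected enone untouched.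

**Step 8**
Reactants: 13 (3R,3aS,4S,8aS)-3,4-dihydroxy-6,8a-dimethyl-3-(propan-2-yl)-2,3,3a,4,5,8a-hexahydroazulen-8(1H)-one; 14 4-acetoxybenzoyl chloride
Product: 16 (3R,3aS,4S,8aS)-3-hydroxy-6,8a-dimethyl-8-oxo-3-(propan-2-yl)-1,2,3,3a,4,5,8,8a-octahydroazulen-4-yl 4-hydroxybenzoate, via aryl acetate 15 (not isolated)
Conditions: 14 (1.3 equiv), Et3N (2 equiv), DMAP (0.1 equiv), CH2Cl2, 0 °C to rt; then pyrrolidine (3 equiv), 0 °C
Reagents that add atoms: none
Why: DMAP-catalysed acylation of the only secondary hydroxyl (the tertiary one is inert) with retention at C4, followed by chemoselective aminolysis of the far more reactive aryl acetate to free the phenol without touching the alkyl benzoate.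

**Compound list**
1 | geranial, (2E)-3,7-dimethylocta-2,6-dienal | CC(C)=CCC/C(C)=C/C=O | starting material
2 | methyl 3-methylbut-3-enoate | COC(=O)CC(C)=C | starting material
3 | (6S)-6-[(1E)-2,6-dimethylhepta-1,5-dien-1-yl]-4-methyl-5,6-dihydro-2H-pyran-2-one | CC1=CC(=O)O[C@@H](C1)/C=C(\C)CCC=C(C)C | intermediate
4 | trimethylsilyl (2Z,5R,6E)-3,7,11-trimethyl-5-(trimethylsilyl)dodeca-2,6,10-trienoate | C[Si](C)(C)OC(=O)/C=C(/C)C[C@@H]([Si](C)(C)C)/C=C(\C)CCC=C(C)C | intermediate
5 | (2Z,5R,6E)-3,7,11-trimethyl-5-(trimethylsilyl)dodeca-2,6,10-trienoic acid | OC(=O)/C=C(/C)C[C@@H]([Si](C)(C)C)/C=C(\C)CCC=C(C)C | intermediate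
6 | (2Z,5R,6E)-3,7,11-trimethyl-5-(trimethylsilyl)dodeca-2,6,10-trienoyl chloride | ClC(=O)/C=C(/C)C[C@@H]([Si](C)(C)C)/C=C(\C)CCC=C(C)C | intermediate
7 | (7S)-3,7-dimethyl-7-(4-methylpent-3-en-1-yl)cyclohepta-2,5-dien-1-one | CC1=CC(=O)[C@@](C)(CCC=C(C)C)C=CC1 | intermediate
8 | (7S)-7-[2-(3,3-dimethyloxiran-2-yl)ethyl]-3,7-dimethylcyclohepta-2,5-dien-1-one (both oxirane epimers) | CC1=CC(=O)[C@@](C)(CCC2OC2(C)C)C=CC1 | intermediate
9 | (7S)-3,7-dimethyl-7-(4-methyl-3-oxopentyl)cyclohepta-2,5-dien-1-one | CC1=CC(=O)[C@@](C)(CCC(=O)C(C)C)C=CC1 | intermediate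
10 | (7R)-6-bromo-5-hydroxy-3,7-dimethyl-7-(4-methyl-3-oxopentyl)cyclohept-2-en-1-one (trans bromohydrin, both diastereomers) | CC1=CC(=O)[C@@](C)(CCC(=O)C(C)C)C(Br)C(O)C1 | intermediate
11 | (7R)-6-bromo-3,7-dimethyl-7-(4-methyl-3-oxopentyl)cyclohept-2-ene-1,5-dione (both C6 epimers) | CC1=CC(=O)[C@@](C)(CCC(=O)C(C)C)C(Br)C(=O)C1 | intermediate
12 | (3R,3aR,8aS)-3-hydroxy-6,8a-dimethyl-3-(propan-2-yl)-1,2,3,3a,5,8a-hexahydroazulene-4,8-dione | CC1=CC(=O)[C@@]2(C)CC[C@@](O)(C(C)C)[C@@H]2C(=O)C1 | intermediate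
13 | (3R,3aS,4S,8aS)-3,4-dihydroxy-6,8a-dimethyl-3-(propan-2-yl)-2,3,3a,4,5,8a-hexahydroazulen-8(1H)-one | CC1=CC(=O)[C@@]2(C)CC[C@@](O)(C(C)C)[C@@H]2[C@@H](O)C1 | intermediate
14 | 4-acetoxybenzoyl chloride | CC(=O)Oc1ccc(cc1)C(Cl)=O | starting material
15 | (3R,3aS,4S,8aS)-3-hydroxy-6,8a-dimethyl-8-oxo-3-(propan-2-yl)-1,2,3,3a,4,5,8,8a-octahydroazulen-4-yl 4-(acetyloxy)benzoate | CC1=CC(=O)[C@@]2(C)CC[C@@](O)(C(C)C)[C@@H]2[C@@H](OC(=O)c2ccc(OC(C)=O)cc2)C1 | intermediate
16 | (3R,3aS,4S,8aS)-3-hydroxy-6,8a-dimethyl-8-oxo-3-(propan-2-yl)-1,2,3,3a,4,5,8,8a-octahydroazulen-4-yl 4-hydroxybenzoate | CC1=CC(=O)[C@@]2(C)CC[C@@](O)(C(C)C)[C@@H]2[C@@H](OC(=O)c2ccc(O)cc2)C1 | target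

**Step count and risks**
Total steps: 8. Longest linear sequence: 8 steps (1 → 16).

The three steps most likely to fail:

Step 6 is the weakest point. Closure of the five-membered ring from a tether on the neighbouring quaternary carbon kinetically favours the cis-fused ketol, so the trans fusion depends on aldol reversibility and on the trans isomer being the more stable one, which is not secured. The enolate may also be quenched by the acidic C5 methylene of the ene-dione. The fallback sets out from 9 and comes back at 12: Wacker oxidation of the isolated ring alkene (Pd(OAc)2, benzoquinone, HBF4, MeCN/H2O), with oxygen going to the carbon remote from the quaternary centre, gives (7S)-3,7-dimethyl-7-(4-methyl-3-oxopentyl)cyclohept-2-ene-1,5-dione F7. This is then cyclised under fully equilibrating protic conditions (KOH, MeOH, 0 °C to rt), where only the five-ring aldol can accumulate and the ring-fusion ratio is thermodynamic, to give 12.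

Step 2 may fail through β-hydride elimination of the allyl–palladium carboxylate to the trienoic acid, or through loss of configuration and alkene geometry by allyl isomerisation. The fallback sets out from 3 and comes back at 7 without silicon. Reduction of the lactone (LiAlH4, Et2O, 0 °C) gives (2Z,5S,6E)-3,7,11-trimethyldodeca-2,6,10-triene-1,5-diol F1. Mitsunobu cyclodehydration through the primary allylic alcohol (PPh3, DIAD) gives (2S)-2-[(1E)-2,6-dimethylhepta-1,5-dien-1-yl]-4-methyl-3,6-dihydro-2H-pyran F2. Deprotonation of the ring O–CH2 (n-BuLi, THF, −78 °C) triggers a [2,3]-Wittig ring expansion that forms the same C–C bond on the same face and gives (7S)-3,7-dimethyl-7-(4-methylpent-3-en-1-yl)cyclohepta-2,5-dien-1-ol F3. MnO2 oxidation returns 7.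

Step 3 may fail through protodesilylation, slow seven-ring closure against allylic strain, or drift of the skipped dienone into conjugation under SnCl4. The fallback sets out from 5 and comes back at 7 with an aldehyde as the electrophile. LiAlH4 reduction gives (2Z,5R,6E)-3,7,11-trimethyl-5-(trimethylsilyl)dodeca-2,6,10-trien-1-ol F4. MnO2 gives (2Z,5R,6E)-3,7,11-trimethyl-5-(trimethylsilyl)dodeca-2,6,10-trienal F5. Intramolecular Hosomi–Sakurai allylation (BF3·OEt2, CH2Cl2, −78 °C), with the same anti SE2′ sense, gives (7S)-3,7-dimethyl-7-(4-methylpent-3-en-1-yl)cyclohepta-2,5-dien-1-ol F6. MnO2 oxidation returns 7.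

**Further compounds**
F1 | step 2 | (2Z,5S,6E)-3,7,11-trimethyldodeca-2,6,10-triene-1,5-diol | OC/C=C(/C)C[C@H](O)/C=C(\C)CCC=C(C)C
F2 | step 2 | (2S)-2-[(1E)-2,6-dimethylhepta-1,5-dien-1-yl]-4-methyl-3,6-dihydro-2H-pyran | CC1=CCO[C@@H](C1)/C=C(\C)CCC=C(C)C
F3 | step 2 | (7S)-3,7-dimethyl-7-(4-methylpent-3-en-1-yl)cyclohepta-2,5-dien-1-ol (either C1 epimer) | CC1=CC(O)[C@@](C)(CCC=C(C)C)C=CC1
F4 | step 3 | (2Z,5R,6E)-3,7,11-trimethyl-5-(trimethylsilyl)dodeca-2,6,10-trien-1-ol | OC/C=C(/C)C[C@@H]([Si](C)(C)C)/C=C(\C)CCC=C(C)C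
F5 | step 3 | (2Z,5R,6E)-3,7,11-trimethyl-5-(trimethylsilyl)dodeca-2,6,10-trienal | O=C/C=C(/C)C[C@@H]([Si](C)(C)C)/C=C(\C)CCC=C(C)C
F6 | step 3 | (7S)-3,7-dimethyl-7-(4-methylpent-3-en-1-yl)cyclohepta-2,5-dien-1-ol (either C1 epimer) | CC1=CC(O)[C@@](C)(CCC=C(C)C)C=CC1
F7 | step 6 | (7S)-3,7-dimethyl-7-(4-methyl-3-oxopentyl)cyclohept-2-ene-1,5-dione | CC1=CC(=O)[C@@](C)(CCC(=O)C(C)C)CC(=O)C1
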